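The cycloheptane is disconnected at the two bonds that tie it to the ring-fusion carbons of the cyclopentane, C1–C10 and C5–C6 (C1 = CH3-bearing fusion carbon, C4 = isopropyl carbinol, C5 = fusion CH, C6 = ester carbon, C7 = ketone, C8/C9 = diol, C10 = CH2). An oxidopyrylium [5+2] cycloaddition builds both at once: the C1=C5 bond of 3-methylcyclopent-2-enone is the two-carbon partner and creates quaternary C1, while 4-methyl-3-oxidopyrylium delivers C6–C10 with the C8 methyl and C9 oxygen. The oxygen bridge is then excised to a flat cross-conjugated dienone, from which C1 relays stereochemistry to C8, C9, C5, C6 and C4. A hydrobenzoin ketal resolves the racemate.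

Key step: step 4

Remark: the cycloaddition gives racemic material as exo and endo adducts. Compounds 7 to 11 are drawn as the exo isomer of the enantiomer that is carried on; both adducts converge at 12, where the antipode is removed as its ketal diastereomer.

Step 1
Reactants: 1 methyl 3-methylfuran-2-carboxylate
Product: 2 (3-methylfuran-2-yl)methanol
Conditions: LiAlH4, THF, 0 °C
Reagents that add atoms: none
Why: Hydride reduction of the ester to the primary alcohol (LiAlH4 reduction); the furan ring is inert and no stereocentre is involved.

Step 2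
Reactants: 2 (3-methylfuran-2-yl)methanol
Product: 3 6-hydroxy-4-methyl-2H-pyran-3(6H)-one
Conditions: mCPBA, CH2Cl2, 0 °C
Reagents that add atoms: mCPBA, OOC(=O)c1cccc(Cl)c1
Why: Achmatowicz rearrangement: oxidation of the furan, opening to the ene-dione and hemiacetal closure by the CH2OH group give the pyranone with the former furan methyl on its C4; the racemic hemiacetal centre is destroyed in step 4.

Step 3
Reactants: 3 6-hydroxy-4-methyl-2H-pyran-3(6H)-one
Product: 4 4-methyl-5-oxo-5,6-dihydro-2H-pyran-2-yl acetate
Conditions: Ac2O, pyridine, DMAP (cat.), CH2Cl2, 0 °C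
Reagents that add atoms: acetic anhydride, CC(=O)OC(C)=O
Why: DMAP-catalysed O-acetylation of the hemiacetal hydroxyl installs the leaving group needed for ylide formation.

Step 4
Reactants: 4 4-methyl-5-oxo-5,6-dihydro-2H-pyran-2-yl acetate; 5 3-methylcyclopent-2-en-1-one
Product: 7 oxa-bridged cycloadduct (exo isomer drawn), via oxidopyrylium ylide 6 (not isolated)
Conditions: Et3N, MeCN, 5 (10 equiv), 80 °C, sealed tube
Reagents that add atoms: none
Why: Et3N eliminates acetic acid from 4 to give the oxidopyrylium ylide 6, a cyclic carbonyl ylide whose two termini (the carbons flanking the ring oxygen) add suprafacially, in a concerted but asynchronous thermal [5+2] (1,3-dipolar type) cycloaddition, across the C1=C5 bond of enone 5. The closest known reaction type is the oxidopyrylium–alkene [5+2] cycloaddition with electron-poor alkenes. The seven-membered carbocycle (C1, C5, C6, C7, C8, C9, C10) closes by this two-bond cycloaddition and first appears as an 8-oxabicyclo[3.2.1]octenone, cis-fused to the cyclopentanone. C1 and C5 arise cis from the suprafacial addition and C6 and C10 are held cis by the oxygen bridge, while the exo/endo relation between the two pairs needs no control because C10, C5 and C6 lose their configuration in steps 6 and 7; the absolute configuration of the quaternary C1 is not controlled (racemate, resolved through the ketal of step 5). The step needs regioselectivity, the ylide carbon next to the oxido carbon (future C10) bonding to the enone β-carbon C1, and this is secured by matching the enolate-like, nucleophilic ylide terminus with the electrophilic β-carbon. The low reactivity of the β,β-disubstituted enone is met by a large excess of 5 at 80 °C, where ylide dimers revert to 6.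

Step 5
Reactants: 7 oxa-bridged cycloadduct
Product: 8 C4 (1R,2R)-1,2-diphenylethane-1,2-diyl ketal of 7
Conditions: (1R,2R)-1,2-diphenylethane-1,2-diol, PPTS (cat.), benzene, reflux, azeotropic removal of water
Reagents that add atoms: (1R,2R)-1,2-diphenylethane-1,2-diol, O[C@H](c1ccccc1)[C@H](O)c1ccccc1
Why: Acid-catalysed ketalization is chemoselective for the saturated cyclopentanone over the conjugated C9 ketone and protects C4 against enolization and β-elimination of the bridge oxygen; racemic 7 gives two diastereomeric ketals that differ at C1 relative to the diol and are carried together to 12.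

Step 6
Reactants: 8 C4 ketal of the cycloadduct
Product: 9 ketal hydroxy enone (C10 now CH2, C6–OH)
Conditions: SmI2 (2.5 equiv), THF/MeOH, −78 °C
Reagents that add atoms: none
Why: Single-electron reduction of the C9 ketone and expulsion of the α-alkoxide (SmI2 cleavage of α-alkoxy ketones) should break the C10–O bond, so that C10 becomes CH2 and the former bridge oxygen remains as C6–OH.

Step 7
Reactants: 9 ketal hydroxy enone
Product: 12 linear dienone ketal, via allylic mesylate 10 (not isolated), via allylic bromide 11 (not isolated)
Conditions: MsCl, Et3N, CH2Cl2, 0 °C; then LiBr, Li2CO3, DMF, 100 °C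
Reagents that add atoms: none
Why: Mesylation, bromide exchange and dehydrobromination (the classical LiBr/Li2CO3 route from γ-substituted enones to dienones) remove the C6 oxygen together with C5–H; bromide exchange equilibrates C6 so that exo- and endo-derived isomers both eliminate, C1 is left as the only ring stereocentre, and the two ketal diastereomers are separated here by crystallization or chromatography.

Step 8
Reactants: 12 linear dienone ketal
Product: 13 7,8-epoxy enone ketal
Conditions: H2O2 (30% aq.), NaOH, MeOH, 0 °C
Reagents that add atoms: hydrogen peroxide, OO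
Why: Weitz–Scheffer nucleophilic epoxidation: hydroperoxide adds 1,4 to C7 because the 1,6 terminus C5 is fully substituted and shielded by the quaternary C1 and the ketal; the epoxide configuration is irrelevant because C7 becomes a ketone and C8 an alkene carbon.

Step 9
Reactants: 13 7,8-epoxy enone ketal
Product: 15 bis-allylic alcohol, via epoxy hydrazone 14 (not isolated)
Conditions: N2H4·H2O, AcOH (cat.), MeOH, 0 °C to rt
Reagents that add atoms: none
Why: Wharton reaction: the hydrazone opens the epoxide to an alkenyl diazene that loses N2, giving the transposed allylic alcohol with oxygen at C7 and the C8=C9 double bond; the carbinol configuration is inconsequential.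

Step 10
Reactants: 15 bis-allylic alcohol
Product: 16 cross-conjugated dienone ketal
Conditions: MnO2, CH2Cl2, rt
Reagents that add atoms: none
Why: MnO2 oxidizes the doubly allylic C7 alcohol under neutral conditions to the cross-conjugated dienone, a nearly planar ring system whose only stereocentre is C1.

Step 11
Reactants: 16 cross-conjugated dienone ketal
Product: 17 8,9-diol enone ketal
Conditions: OsO4 (cat.), N-methylmorpholine N-oxide, citric acid, t-BuOH/H2O, rt
Reagents that add atoms: N-methylmorpholine N-oxide, C[N+]1([O-])CCOCC1; water, O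
Why: Syn dihydroxylation is expected at the less hindered C8=C9 bond (C5=C6 is flanked by the quaternary C1 and the ketal carbon) and from the face opposite the pseudoaxial C1 methyl, the only group standing out of the flat dienone, which sets C8–OH and C9–OH cis to each other and anti to that methyl; citric acid keeps the medium near neutral.

Step 12
Reactants: 17 8,9-diol enone ketal
Product: 18 trans-fused diol ketone ketal
Conditions: H2 (1 atm), [Ir(cod)(PCy3)(py)]PF6 (cat.), CH2Cl2, rt
Reagents that add atoms: none
Why: Hydroxyl-directed homogeneous hydrogenation: the homoallylic tertiary C8–OH binds the cationic iridium and hydrogen is delivered to the same face of C5=C6, placing C5–H anti to the C1 methyl (trans ring fusion), whereas undirected heterogeneous hydrogenation of such ring-fusion enones tends to give the cis isomer.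

Step 13
Reactants: 18 trans-fused diol ketone ketal
Product: 19 8,9-acetonide of 18
Conditions: 2-methoxypropene, PPTS (cat.), CH2Cl2, 0 °C
Reagents that add atoms: 2-methoxypropene, COC(C)=C
Why: Kinetic acetonide formation on the cis 8,9-diol protects the C9–OH, whose β-hydroxy ketone relation to C7 would allow retro-aldol cleavage in the basic step that follows; the diphenyl dioxolane is stable to these conditions.

Step 14
Reactants: 19 8,9-acetonide
Product: 21 C6 hydroxy ketone, via potassium enolate 20 (not isolated)
Conditions: KN(SiMe3)2, THF, −78 °C; then 2-(phenylsulfonyl)-3-phenyloxaziridine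
Reagents that add atoms: 2-(phenylsulfonyl)-3-phenyloxaziridine, O=S(=O)(c1ccccc1)N1OC1c1ccccc1
Why: Oxaziridine oxidation of the enolate, which can form only toward C6 because C8 is quaternary; the oxidant should approach anti to the C1 methyl (1,3 to C6), placing C6–OH cis to C5–H, which is also the equatorial, thermodynamically preferred orientation of this epimerizable centre.

Step 15
Reactants: 21 C6 hydroxy ketone
Product: 22 6-hydroxy-4,7-dione acetonide
Conditions: H2 (3 atm), Pd(OH)2/C, EtOAc/EtOH, rt
Reagents that add atoms: none
Why: Hydrogenolysis of the two benzylic C–O bonds of the diphenyl dioxolane releases the C4 ketone under neutral conditions, which avoids epimerization of the adjacent C5 and β-elimination of the C6 hydroxyl.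

Step 16
Reactants: 22 6-hydroxy-4,7-dione acetonide
Product: 23 C4 isopropyl carbinol
Conditions: iPrMgCl (3 equiv), LaCl3·2LiCl, THF, −40 °C
Reagents that add atoms: isopropylmagnesium chloride, CC(C)[Mg]Cl
Why: Lanthanum-promoted Grignard 1,2-addition with suppressed enolization; attack on the trans-fused cyclopentanone from the face of C5–H, opposite the C5–C6 bond and the C1 methyl, puts isopropyl cis to C5–H and the hydroxyl cis to the C1 methyl, while the C7 ketone, flanked by quaternary C8 and the C6 alkoxide, should not react.

Step 17
Reactants: 23 C4 isopropyl carbinol; 24 4-acetoxybenzoyl chloride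
Product: 25 C6 4-acetoxybenzoate
Conditions: pyridine, DMAP (cat.), CH2Cl2, 0 °C to rt
Reagents that add atoms: none
Why: DMAP-catalysed acylation of the only secondary hydroxyl (C6–OH); the tertiary C4 hydroxyl is inert under these conditions.

Step 18
Reactants: 25 C6 4-acetoxybenzoate
Product: 26 target compound
Conditions: HCl (1 M aq.), MeOH, rt
Reagents that add atoms: none
Why: Acid cleaves the acetonide and transesterifies the phenolic acetate (aryl acetates undergo acid methanolysis much faster than the hindered secondary aroyl ester), and acidic conditions avoid retro-aldol cleavage at C8–C9 and acyl migration.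

Compound list
1 | methyl 3-methylfuran-2-carboxylate | COC(=O)c1occc1C | starting material
2 | (3-methylfuran-2-yl)methanol | OCc1occc1C | intermediate
3 | 6-hydroxy-4-methyl-2H-pyran-3(6H)-one (racemic hemiacetal) | CC1=CC(O)OCC1=O | intermediate
4 | 4-methyl-5-oxo-5,6-dihydro-2H-pyran-2-yl acetate (racemic) | CC(=O)OC1OCC(=O)C(C)=C1 | intermediate
5 | 3-methylcyclopent-2-en-1-one | CC1=CC(=O)CC1 | starting material
6 | 4-methylpyrylium-3-olate (4-methyl-3-oxidopyrylium), not isolated | Cc1cc[o+]cc1[O-] | intermediate
7 | cycloadduct: cyclopentanone (C4=O) cis-fused at C1–C5 to an 8-oxabicyclo[3.2.1]oct-3-en-2-one (C9=O, C7=C8 with CH3 on C8, oxygen bridging C6 and C10); exo isomer, C1 methyl on the face opposite the bridge oxygen; racemic, drawn with the target C1 configuration | O=C1CC[C@]2(C)[C@H]3C(=O)C(C)=C[C@H](O3)[C@H]12 | intermediate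
8 | C4 (1R,2R)-1,2-diphenylethane-1,2-diyl ketal of 7 | O1[C@H](c2ccccc2)[C@@H](c2ccccc2)OC13CC[C@]4(C)[C@H]5C(=O)C(C)=C[C@H](O5)[C@H]34 | intermediate
9 | ketal hydroxy enone: C9 ketone, C7=C8, C10 CH2, C6–OH anti to the C1 methyl, cis ring fusion | O1[C@H](c2ccccc2)[C@@H](c2ccccc2)OC13CC[C@]4(C)CC(=O)C(C)=C[C@H](O)[C@H]34 | intermediate
10 | C6 methanesulfonate of 9, not isolated | O1[C@H](c2ccccc2)[C@@H](c2ccccc2)OC13CC[C@]4(C)CC(=O)C(C)=C[C@H](OS(C)(=O)=O)[C@H]34 | intermediate
11 | C6 bromide (C6 equilibrating; inverted epimer drawn), not isolated | O1[C@H](c2ccccc2)[C@@H](c2ccccc2)OC13CC[C@]4(C)CC(=O)C(C)=C[C@@H](Br)[C@H]34 | intermediate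
12 | linear dienone ketal: C9 ketone conjugated with C7=C8 and C5=C6; C1 the only ring stereocentre | O1[C@H](c2ccccc2)[C@@H](c2ccccc2)OC13CC[C@]4(C)CC(=O)C(C)=CC=C34 | intermediate
13 | 7,8-epoxide of 12 (epoxide oxygen drawn anti to the C1 methyl; either face serves) | O1[C@H](c2ccccc2)[C@@H](c2ccccc2)OC13CC[C@]4(C)CC(=O)[C@]5(C)O[C@@H]5C=C34 | intermediate
14 | C9 hydrazone of 13, not isolated | O1[C@H](c2ccccc2)[C@@H](c2ccccc2)OC13CC[C@]4(C)CC(=NN)[C@]5(C)O[C@@H]5C=C34 | intermediate
15 | bis-allylic alcohol: C7–OH between C5=C6 and C8=C9 (carbinol configuration inconsequential) | O1[C@H](c2ccccc2)[C@@H](c2ccccc2)OC13CC[C@]4(C)CC=C(C)[C@H](O)C=C34 | intermediate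
16 | cross-conjugated dienone ketal: C7 ketone between C5=C6 and C8=C9 | O1[C@H](c2ccccc2)[C@@H](c2ccccc2)OC13CC[C@]4(C)CC=C(C)C(=O)C=C34 | intermediate
17 | 8,9-diol (both hydroxyls anti to the C1 methyl), C7 ketone, C5=C6, C4 ketal | O1[C@H](c2ccccc2)[C@@H](c2ccccc2)OC13CC[C@]4(C)C[C@H](O)[C@](C)(O)C(=O)C=C34 | intermediate
18 | saturated C7 ketone: C5–H cis to the C8 and C9 hydroxyls, trans ring fusion, C4 ketal | O1[C@H](c2ccccc2)[C@@H](c2ccccc2)OC13CC[C@]4(C)C[C@H](O)[C@](C)(O)C(=O)C[C@@H]34 | intermediate
19 | 8,9-acetonide of 18 | O1[C@H](c2ccccc2)[C@@H](c2ccccc2)OC13CC[C@]4(C)C[C@H](OC(C)(C)O5)[C@@]5(C)C(=O)C[C@@H]34 | intermediate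
20 | potassium C6=C7 enolate of 19, not isolated | O1[C@H](c2ccccc2)[C@@H](c2ccccc2)OC13CC[C@]4(C)C[C@H](OC(C)(C)O5)[C@@]5(C)C([O-])=C[C@@H]34.[K+] | intermediate
21 | C6 hydroxy ketone: C6–OH cis to C5–H; acetonide and C4 ketal in place | O1[C@H](c2ccccc2)[C@@H](c2ccccc2)OC13CC[C@]4(C)C[C@H](OC(C)(C)O5)[C@@]5(C)C(=O)[C@H](O)[C@@H]34 | intermediate
22 | 6-hydroxy-4,7-dione 8,9-acetonide (trans-fused) | O=C1CC[C@]2(C)C[C@H](OC(C)(C)O3)[C@@]3(C)C(=O)[C@H](O)[C@H]21 | intermediate
23 | C4 carbinol: isopropyl cis to C5–H, hydroxyl cis to the C1 methyl; C6–OH, C7 ketone, 8,9-acetonide | CC(C)[C@]1(O)CC[C@]2(C)C[C@H](OC(C)(C)O3)[C@@]3(C)C(=O)[C@H](O)[C@H]21 | intermediate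
24 | 4-acetoxybenzoyl chloride | CC(=O)Oc1ccc(cc1)C(Cl)=O | starting material
25 | C6 4-acetoxybenzoate of 23 | CC(C)[C@]1(O)CC[C@]2(C)C[C@H](OC(C)(C)O3)[C@@]3(C)C(=O)[C@H](OC(=O)c3ccc(OC(C)=O)cc3)[C@H]21 | intermediate
26 | target: 4-hydroxybenzoate of the 4,8,9-trihydroxy-7-oxo daucane | CC(C)[C@]1(O)CC[C@]2(C)C[C@H](O)[C@](C)(O)C(=O)[C@H](OC(=O)c3ccc(O)cc3)[C@H]21 | target

Total step count: 18. Longest linear sequence: 18 steps (1 to 26).

Steps most likely to fail

Step 4. Dimerization of the ylide may outrun addition to the hindered β,β-disubstituted enone, or the two bonds may form with the reverse orientation. Fallback, setting out from 4 and returning at 7: the doubly activated dipolarophile allyl 2-methyl-5-oxocyclopent-1-ene-1-carboxylate (CC1=C(C(=O)OCC=C)C(=O)CC1) is used under the same base conditions at lower temperature to give the allyl ester cycloadduct F1. Pd(PPh3)4 and morpholine in THF then remove the allyl group, and the resulting β-keto acid decarboxylates to 7.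

Step 6. Electron transfer into the conjugated enone may break the vinylogous C6–O bond instead of the C10–O bond. Fallback, setting out from 8 and returning at 10: the enone is first epoxidized (H2O2, NaOH, MeOH) to the bridged epoxy ketone F2. SmI2 (5 equiv, THF/MeOH, −78 °C) then cleaves the epoxide C8–O bond and the C10–O bond, both unambiguously α to the ketone, to give the dihydroxy ketone F3. MsCl and Et3N convert F3 to the bis-mesylate F4, which is not isolated and loses its β-mesyloxy group by elimination to give mesylate 10; the second stage of step 7 follows.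

Step 12. The congested C5=C6 bond may resist the iridium catalyst, or hydrogen may arrive undirected from the face of the angular methyl and give the cis ring fusion. Fallback, setting out from 17 and returning at 19: the diol is protected first (2-methoxypropene, PPTS) as the acetonide enone F5. Conjugate hydride reduction with (i-Bu)2AlH and t-BuCu (HMPA, THF, −50 °C), in which the bulky hydride reagent attacks C5 from the face opposite the C1 methyl, then gives 19.

Further compounds
F1 | step 4 | allyl ester cycloadduct (7 carrying CO2CH2CH=CH2 at C5 in place of H) | O=C1CC[C@]2(C)[C@H]3C(=O)C(C)=C[C@H](O3)[C@]12C(=O)OCC=C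
F2 | step 6 | 7,8-epoxide of 8 (epoxide on the face of the bridge oxygen) | O1[C@H](c2ccccc2)[C@@H](c2ccccc2)OC13CC[C@]4(C)[C@H]5C(=O)[C@]6(C)O[C@@H]6[C@H](O5)[C@H]34
F3 | step 6 | ketal 6,7-dihydroxy C9 ketone (C8 epimers) | O1[C@H](c2ccccc2)[C@@H](c2ccccc2)OC13CC[C@]4(C)CC(=O)C(C)[C@H](O)[C@H](O)[C@H]34
F4 | step 6 | 6,7-bis(methanesulfonate) of F3 | O1[C@H](c2ccccc2)[C@@H](c2ccccc2)OC13CC[C@]4(C)CC(=O)C(C)[C@H](OS(C)(=O)=O)[C@H](OS(C)(=O)=O)[C@H]34
F5 | step 12 | 8,9-acetonide of 17 | O1[C@H](c2ccccc2)[C@@H](c2ccccc2)OC13CC[C@]4(C)C[C@H](OC(C)(C)O5)[C@@]5(C)C(=O)C=C34
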